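The ring is numbered C1 (carbonyl between the methoxy and octadecyl carbons), C2 (OMe), C3 (H), C4 (carbonyl), C5 (H) and C6 (octadecyl). The quinone is cut into two three-carbon halves, C3–C4–C5 and C2–C1–C6. The 1,3-placement of oxygen at C2 and C4 and of the alkyl group at C6 gives the halves matching polarity: a 1,3-dinucleophile (Chan's diene, an acetoacetate bis-silyl enol ether) and a 1,3-dielectrophile (the acyl ketene acetal C18H37COCH=C(OMe)2). Their TiCl4-mediated formal [3+3] cyclocondensation forms the C2–C3 and C5–C6 bonds in one operation and delivers the benzenoid ring with the methoxy group in place. Ester removal and para-oxidation at C1 finish the quinone.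

Key step: step 2

Remark: diene 4 is taken as the commercial reagent, a mixture of geometric isomers at its ketene acetal double bond; this geometry is lost in product 6, and the target has no stereocentre.

Step 1
Reactants: 1 nonadecanoyl chloride; 2 1,1-dimethoxyethene (ketene dimethyl acetal)
Product: 3 1,1-dimethoxyhenicos-1-en-3-one
Conditions: 2 (1.5 equiv), pyridine (1.5 equiv), CH2Cl2, 0 °C to 20 °C; filtration through basic alumina, used without storage
Reagents that add atoms: none
Why: C-acylation of the strongly nucleophilic ketene acetal by the acylpyridinium ion and loss of the α-proton should give the push-pull acyl ketene acetal (acylation of a ketene acetal), pyridine being chosen over a trialkylamine to keep dehydrochlorination of 1 to the alkylketene slow.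

Step 2
Reactants: 3 1,1-dimethoxyhenicos-1-en-3-one; 4 1-methoxy-1,3-bis(trimethylsilyloxy)buta-1,3-diene (Chan's diene)
Product: 6 methyl 2-hydroxy-4-methoxy-6-octadecylbenzoate, via methyl (5E)-5-methoxy-3,7-dioxopentacos-5-enoate 5 (not isolated)
Conditions: 4 (1.2 equiv), TiCl4 (1.1 equiv), CH2Cl2, −78 °C to 20 °C; then 1 M HCl
Reagents that add atoms: none
Why: TiCl4 binds the carbonyl oxygen of 3 and makes the ketene acetal carbon a dialkoxycarbenium-like centre; the terminal CH2 of diene 4 adds there (vinylogous Mukaiyama addition) and one methoxide is expelled, which forms the bond from the methoxy-bearing ring carbon to its CH neighbour and leaves the β-methoxy enone 5 with its silyl ketene acetal end intact. That nucleophilic carbon then attacks the titanium-activated ketone in a Mukaiyama aldol closure (6-(enolexo)-exo-trig), forming the bond from the octadecyl-bearing carbon to the ring carbon that carries the ester, and loss of silanol and enolisation aromatise the ring. The closest known reaction type is the TiCl4-mediated formal [3+3] cyclocondensation (cycloaromatisation) of 1,3-bis(silyloxy)-1,3-dienes with masked 1,3-dicarbonyl electrophiles, which includes β,β-dialkoxy enones. No stereocentre is formed; the enol ether double bond of 5 must be E so that the chain ends can meet, which the low rotation barrier of the push-pull alkene and reversible titanium chelation should allow. The step needs attack at the acetal carbon before the ketone and retention of exactly one methoxy group: the chelated push-pull system is most electrophilic at the acetal carbon, and after the first substitution that carbon is a vinylogous ester that no longer competes with the ketone for the tethered nucleophile. The opposite orientation of the two partners would place the ester on the other CH carbon and would still converge on phenol 8 after step 3.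

Step 3
Reactants: 6 methyl 2-hydroxy-4-methoxy-6-octadecylbenzoate
Product: 8 3-methoxy-5-octadecylphenol, via 2-hydroxy-4-methoxy-6-octadecylbenzoic acid 7 (not isolated)
Conditions: KOH (10 equiv), DMSO–H2O (4:1), 120 °C; then 3 M HCl, dioxane, 100 °C
Reagents that add atoms: none
Why: Saponification (acyl–oxygen cleavage) of the hindered salicylate in hot aqueous DMSO followed by acid-promoted protodecarboxylation of the electron-rich salicylic acid 7 (ipso protonation ortho and para to the two oxygen donors) should give the phenol, as in the classical olivetol and orcinol preparations.

Step 4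
Reactants: 8 3-methoxy-5-octadecylphenol
Product: 9 2-methoxy-6-octadecylcyclohexa-2,5-diene-1,4-dione (2-methoxy-6-octadecyl-1,4-benzoquinone)
Conditions: (KSO3)2NO (3 equiv), KH2PO4, Aliquat 336 (5 mol %), CH2Cl2–H2O, 20 °C
Reagents that add atoms: potassium nitrosodisulfonate (Fremy's salt), [K+].[K+].[O]N(S(=O)(=O)[O-])S(=O)(=O)[O-]
Why: Teuber oxidation, in which one nitrosodisulfonate radical abstracts the phenolic hydrogen, a second couples with the aryloxyl radical at the free para carbon and the adduct collapses to the para-quinone with loss of imidodisulfonate, the known outcome for 3-alkoxy-5-alkylphenols.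

Compound list
1 | nonadecanoyl chloride | CCCCCCCCCCCCCCCCCCC(=O)Cl | starting material
2 | 1,1-dimethoxyethene (ketene dimethyl acetal) | C=C(OC)OC | starting material
3 | 1,1-dimethoxyhenicos-1-en-3-one | CCCCCCCCCCCCCCCCCCC(=O)C=C(OC)OC | intermediate
4 | 1-methoxy-1,3-bis(trimethylsilyloxy)buta-1,3-diene (Chan's diene, geometric mixture at the ketene acetal double bond) | COC(O[Si](C)(C)C)=CC(=C)O[Si](C)(C)C | starting material
5 | methyl (5E)-5-methoxy-3,7-dioxopentacos-5-enoate (present in the flask as its silyl and titanium enolate) | CCCCCCCCCCCCCCCCCCC(=O)/C=C(/OC)CC(=O)CC(=O)OC | intermediate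
6 | methyl 2-hydroxy-4-methoxy-6-octadecylbenzoate | CCCCCCCCCCCCCCCCCCc1cc(OC)cc(O)c1C(=O)OC | intermediate
7 | 2-hydroxy-4-methoxy-6-octadecylbenzoic acid | CCCCCCCCCCCCCCCCCCc1cc(OC)cc(O)c1C(=O)O | intermediate
8 | 3-methoxy-5-octadecylphenol | CCCCCCCCCCCCCCCCCCc1cc(O)cc(OC)c1 | intermediate
9 | 2-methoxy-6-octadecylcyclohexa-2,5-diene-1,4-dione | CCCCCCCCCCCCCCCCCCC1=CC(=O)C=C(OC)C1=O | target

Total step count: 4
Longest linear sequence: 4 steps (1 → 3 → 6 → 8 → 9)

Steps most likely to fail

Step 2 (key step). The risk is Lewis-acid-induced demethylation or hydrolysis of the ketene acetal before the first C–C bond forms, or closure of the open-chain adduct through oxygen to a pyranone instead of through carbon. The fallback replaces the Lewis-acid annulation by an anionic one and sets out from 3. Compound 3 is added to the sodium enolate of dimethyl 3-oxopentanedioate (COC(=O)CC(=O)CC(=O)OC; NaH, THF, 0 °C to reflux). Addition–elimination at the acetal carbon followed by intramolecular Knoevenagel-type condensation on the ketone should give dimethyl 2-hydroxy-4-methoxy-6-octadecylbenzene-1,3-dicarboxylate F1; this base-mediated annulation is known for α-oxo ketene dithioacetals and β-alkoxy enones. Saponification under the conditions of step 3 should give 2-hydroxy-4-methoxy-6-octadecylbenzene-1,3-dicarboxylic acid F2, which loses both carboxyl groups on acidification and heating. The fallback comes back to the route at 8.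

Step 1. The risk is dehydrochlorination of 1 to the alkylketene and its [2+2] cycloaddition with 2, a second acylation of the product, or hydrolysis of the acyl ketene acetal during isolation. The fallback acylates a chloroalkene and then exchanges chloride for methoxide, and sets out from 1. AlCl3-promoted Friedel–Crafts-type acylation of 1,1-dichloroethene (C=C(Cl)Cl; CH2Cl2, 0 °C) should give 1,1,1-trichlorohenicosan-3-one F3, which loses HCl with Et3N to give 1,1-dichlorohenicos-1-en-3-one F4. Two addition–eliminations with NaOMe (2.1 equiv, MeOH, 0 °C) should replace both vinylic chlorides. The fallback comes back to the route at 3.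

Step 3. The risk is incomplete acyl–oxygen cleavage of the di-ortho-substituted ester, or attack on the aryl methyl ether when the conditions are forced. The fallback uses alkyl–oxygen instead of acyl–oxygen cleavage and sets out from 6. SN2 demethylation of the ester by lithium propane-1-thiolate (3 equiv, DMF, 20 °C) should give the carboxylate of 7 under conditions at which aryl methyl ethers survive. Acidification and warming then decarboxylate it, and the fallback comes back to the route at 8; it makes no new compound.

Further compounds
F1 | step 2 | dimethyl 2-hydroxy-4-methoxy-6-octadecylbenzene-1,3-dicarboxylate | CCCCCCCCCCCCCCCCCCc1cc(OC)c(C(=O)OC)c(O)c1C(=O)OC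
F2 | step 2 | 2-hydroxy-4-methoxy-6-octadecylbenzene-1,3-dicarboxylic acid | CCCCCCCCCCCCCCCCCCc1cc(OC)c(C(=O)O)c(O)c1C(=O)O
F3 | step 1 | 1,1,1-trichlorohenicosan-3-one | CCCCCCCCCCCCCCCCCCC(=O)CC(Cl)(Cl)Cl
F4 | step 1 | 1,1-dichlorohenicos-1-en-3-one | CCCCCCCCCCCCCCCCCCC(=O)C=C(Cl)Cl
F0 | step 3 | none | none
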